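**Plan**
- **Cuts:** first the four O-benzyl bonds. Next ring A of the flavanone half at C8-C8a and C4a-C5, then ring C at C2-C3 and O1-C8a, and last the C3'-C6'' biaryl bond.
- **Enabling feature:** ring A (C4a, C5, C6, C7, C8, C8a) has methoxy on C5, next to the C4 carbonyl, and hydroxyl on C7. This matches the oxygen pattern at C1 and C3 of 1,1-dimethoxy-3-(trimethylsilyloxy)buta-1,3-diene, so C5 to C8 can be added to the C4a=C8a bond of a monocyclic ring C and no chelated phenol has to be methylated selectively.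
- **Forward order:** the apigenin rings are bought. The biaryl bond comes from a Suzuki-Miyaura coupling, ring C from a hetero-Diels-Alder reaction on the biaryl aldehyde, and ring A last from a (4+2) annulation with aromatisation.
- **Activation:** C4a carries a phenylsulfinyl group. It makes the vinylogous ester a better dienophile and then leaves by syn elimination with the cis hydrogen on C8a that the cycloaddition itself installs.
- **Stereochemistry:** C2 is the only stereocentre. It is set by BINOL-titanium catalysed addition to the Si face of the aldehyde and is afterwards kept away from base, Lewis acid and strong acid.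

Key step: step 12

Notation: Ar = 4-(benzyloxy)-3-(5,7,4'-tri-O-benzylapigenin-6-yl)phenyl. Pyranone C5 and C6 become flavanone C4a and C8a.
Assumption: the (S)-BINOL titanium catalyst is taken to deliver the diene to the Si face of the biaryl aldehyde, as in its other additions to aromatic aldehydes. The sense is to be checked on the dihydropyranone, and the (R)-ligand is used if it proves opposite.
Remark: the C3'-C6'' axis is treated as freely rotating on the preparative time scale, so C2 is the only stereo-element.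

**Step 1**
Reactants: 1 apigenin
Product: 2 7,4'-di-O-benzylapigenin
Conditions: BnBr (2.2 equiv), K2CO3, DMF, rt
Reagents that add atoms: benzyl bromide, BrCc1ccccc1
Why: Williamson etherification, in which the 7- and 4'-phenols are alkylated while the 5-hydroxyl, hydrogen-bonded to the C4 carbonyl, is too weak a nucleophile under carbonate at room temperature.

**Step 2**
Reactants: 2 7,4'-di-O-benzylapigenin
Product: 3 7,4'-di-O-benzyl-6-iodoapigenin
Conditions: benzyltrimethylammonium dichloroiodate (1.1 equiv), CaCO3, CH2Cl2-MeOH, rt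
Reagents that add atoms: benzyltrimethylammonium dichloroiodate, C[N+](C)(C)Cc1ccccc1.Cl[I-]Cl
Why: Electrophilic aromatic iodination, in which the free 5-hydroxyl makes its ortho position C6 the more activated site, so iodine should enter at C6 and not C8 while CaCO3 takes up the HCl.

**Step 3**
Reactants: 3 7,4'-di-O-benzyl-6-iodoapigenin
Product: 4 5,7,4'-tri-O-benzyl-6-iodoapigenin
Conditions: BnBr (1.5 equiv), K2CO3, DMF, 60 °C
Reagents that add atoms: benzyl bromide, BrCc1ccccc1
Why: Williamson etherification under warmer conditions breaks the chelate and caps the last phenol, and the aryl iodide is inert to carbonate.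

**Step 4**
Reactants: 5 3-bromo-4-hydroxybenzaldehyde
Product: 6 4-(benzyloxy)-3-bromobenzaldehyde
Conditions: BnBr (1.1 equiv), K2CO3, DMF, rt
Reagents that add atoms: benzyl bromide, BrCc1ccccc1
Why: Williamson etherification of an acidic para-formyl phenol, which leaves the aldehyde and the bromide untouched.

**Step 5**
Reactants: 6 4-(benzyloxy)-3-bromobenzaldehyde
Product: 7 4-(benzyloxy)-3-(4,4,5,5-tetramethyl-1,3,2-dioxaborolan-2-yl)benzaldehyde
Conditions: B2pin2, PdCl2(dppf) (3 mol %), KOAc, 1,4-dioxane, 85 °C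
Reagents that add atoms: bis(pinacolato)diboron, CC1(C)OB(OC1(C)C)B1OC(C)(C)C(C)(C)O1
Why: Miyaura borylation, in which the weak acetate base tolerates the aldehyde, and boron is placed on the less hindered ring, which is also less prone to protodeboronation.

**Step 6**
Reactants: 4 5,7,4'-tri-O-benzyl-6-iodoapigenin; 7 4-(benzyloxy)-3-(4,4,5,5-tetramethyl-1,3,2-dioxaborolan-2-yl)benzaldehyde
Product: 8 4-(benzyloxy)-3-(5,7,4'-tri-O-benzylapigenin-6-yl)benzaldehyde (Ar-CHO)
Conditions: Pd(OAc)2 (5 mol %), SPhos (10 mol %), K3PO4 (3 equiv), toluene-H2O, 90 °C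
Reagents that add atoms: none
Why: Suzuki-Miyaura coupling, in which the bulky electron-rich biaryl phosphine is suited to a doubly ortho-substituted iodide and a tri-ortho-substituted biaryl, and it is run before any stereocentre exists so the base can do no stereochemical harm.

**Step 7**
Reactants: 8 Ar-CHO; 9 (E)-1-methoxy-3-(trimethylsilyloxy)buta-1,3-diene
Product: 11 (2S)-2-Ar-2,3-dihydro-4H-pyran-4-one, via O-silyl aldol adduct 10 (not isolated)
Conditions: Ti(OiPr)4 (10 mol %), (S)-BINOL (20 mol %), 4 Å MS, CH2Cl2-Et2O, -20 °C; then CF3CO2H (cat.), CH2Cl2, 0 °C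
Reagents that add atoms: none
Why: Catalytic asymmetric hetero-Diels-Alder reaction in its Mukaiyama aldol-cyclisation variant, in which the titanium binaphtholate binds the aldehyde and lets the diene CH2 reach only the Si face, setting C2 as S in 10, and acid then closes ring C by 6-endo oxa-Michael addition with loss of methanol.

**Step 8**
Reactants: 11 (2S)-2-Ar-2,3-dihydro-4H-pyran-4-one
Product: 13 (2S)-2-Ar-5-(phenylsulfanyl)-2,3-dihydro-4H-pyran-4-one, via chloro sulfide adduct 12 (not isolated)
Conditions: PhSCl (1.05 equiv), CH2Cl2, -78 °C; then Et3N (1.2 equiv), -78 to 0 °C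
Reagents that add atoms: benzenesulfenyl chloride, ClSc1ccccc1
Why: Vinylic sulfenylation by electrophilic addition-elimination, in which sulfur adds to the nucleophilic C5 of the enol ether double bond (12), Et3N removes HCl through the acidic C5 hydrogen, and a sulfenyl chloride without Lewis acid prefers an alkene to the acyl-deactivated flavone ring, where a bromonium source would compete at C8''.

**Step 9**
Reactants: 13 (2S)-2-Ar-5-(phenylsulfanyl)-2,3-dihydro-4H-pyran-4-one
Product: 14 (2S)-2-Ar-5-(phenylsulfinyl)-2,3-dihydro-4H-pyran-4-one (both sulfur epimers, used together)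
Conditions: mCPBA (1.0 equiv), CH2Cl2, -78 to -30 °C
Reagents that add atoms: 3-chloroperbenzoic acid, O=C(OO)c1cccc(Cl)c1
Why: Chemoselective sulfide-to-sulfoxide oxidation, in which sulfur is by far the most nucleophilic site, both acceptor-substituted alkenes are inert to one equivalent of peracid in the cold, and the configuration at sulfur is irrelevant because sulfur is lost in step 12.

**Step 10**
Reactants: 15 1,1-dimethoxyethene
Product: 16 4,4-dimethoxybut-3-en-2-one
Conditions: AcCl (1.0 equiv), 15 (2.2 equiv), Et2O, 0 °C to rt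
Reagents that add atoms: acetyl chloride, CC(=O)Cl
Why: C-acylation of a ketene acetal by an acid chloride (addition-elimination), in which a second equivalent of 15 takes up the HCl and breaks down to methyl acetate and chloromethane.

**Step 11**
Reactants: 16 4,4-dimethoxybut-3-en-2-one
Product: 17 1,1-dimethoxy-3-(trimethylsilyloxy)buta-1,3-diene
Conditions: LiN(iPr)2, THF, -78 °C; then Me3SiCl, -78 °C to rt; distilled and used fresh
Reagents that add atoms: chlorotrimethylsilane, C[Si](C)(C)Cl
Why: Kinetic enolisation of the methyl ketone followed by O-silylation (silyl enol ether formation) gives the cross-conjugated diene.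

**Step 12**
Reactants: 14 (2S)-2-Ar-5-(phenylsulfinyl)-2,3-dihydro-4H-pyran-4-one; 17 1,1-dimethoxy-3-(trimethylsilyloxy)buta-1,3-diene
Product: 21 (2S)-4'-(benzyloxy)-7-hydroxy-5-methoxy-3'-(5,7,4'-tri-O-benzylapigenin-6-yl)flavanone, via sulfinyl cycloadduct 18 (not isolated), via cyclohexadiene acetal 19 (not isolated), via 7-O-trimethylsilyl flavanone 20 (not isolated)
Conditions: 17 (4 equiv), toluene, 25 to 80 °C, sealed tube; then 1 M aq HCl-THF, 0 °C
Reagents that add atoms: none
Why: Proposed new method: the CH2 terminus of 17, its most nucleophilic carbon, bonds to pyranone C6 (future C8a), which is the beta carbon of both the ketone and the vinyl sulfoxide, and the ketene acetal carbon bonds to pyranone C5 (future C4a), either in one asynchronous (4+2) event or by Michael addition followed by collapse of the doubly stabilised carbanion onto the dimethoxycarbenium ion, so that ring A closes as a six-membered carbocycle by intermolecular (4+2) annulation (18). Suprafacial addition sets the sulfinyl group on C4a and the hydrogen on C8a cis, the geometry that thermal syn elimination of benzenesulfenic acid demands, and because C4 and C5 carry no hydrogen only C4a=C8a can form (19), whereas a halogen at C4a would lack an anti hydrogen and would leave O1 as the group more likely to depart. 1,4-Loss of methanol from 19 (hydrogen from C8, one methoxy from C5) gives arene 20 and dilute acid frees the 7-hydroxyl, which leaves methoxy on C5 and hydroxyl on C7. The closest known reaction types are the regiospecific cycloadditions of 1,1-dialkoxy-3-silyloxy dienes to halo- and sulfinylquinones, of oxygenated dienes to 2-sulfinyl cycloalkenones with spontaneous sulfenic acid loss, and of silyloxy dienes to chromones with an acceptor at C3; what has not been shown is a monocyclic 2,3-dihydropyran-4-one as the two-carbon partner. The centres at C4a, C8a and sulfur are transient and need no control, no new stereocentre survives, and C2 keeps its configuration because none of its bonds is touched and neither base nor Lewis acid, which could open ring C or ionise the 4-alkoxybenzylic C2-O1 bond, is present. Regioselectivity is required and follows from the matched polarity of the diene CH2 terminus and C8a, and site selectivity follows because the flavone C2''=C3'' bond has one acceptor only and no leaving group.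

**Step 13**
Reactants: 21 (2S)-4'-(benzyloxy)-7-hydroxy-5-methoxy-3'-(5,7,4'-tri-O-benzylapigenin-6-yl)flavanone
Product: 22 (2S)-4',7-dihydroxy-5-methoxy-3'-(apigenin-6-yl)flavanone (CNP0332590.1)
Conditions: H2 (1 atm), 10% Pd/C, THF-MeOH, rt
Reagents that add atoms: none
Why: Catalytic hydrogenolysis of benzyl aryl ethers under neutral conditions, in which the flavone double bond, the two aryl ketones and the C2-O1 bond react much more slowly at one atmosphere, the 5-methoxy group is untouched, and no base is present to open ring C, so C2 stays S.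

**Compound list**
1 | apigenin | O=c1cc(-c2ccc(O)cc2)oc2cc(O)cc(O)c12 | starting material
2 | 7,4'-di-O-benzylapigenin | O=c1cc(-c2ccc(OCc3ccccc3)cc2)oc2cc(OCc3ccccc3)cc(O)c12 | intermediate
3 | 7,4'-di-O-benzyl-6-iodoapigenin | Ic1c(OCc2ccccc2)cc2oc(-c3ccc(OCc4ccccc4)cc3)cc(=O)c2c1O | intermediate
4 | 5,7,4'-tri-O-benzyl-6-iodoapigenin | Ic1c(OCc2ccccc2)cc2oc(-c3ccc(OCc4ccccc4)cc3)cc(=O)c2c1OCc1ccccc1 | intermediate
5 | 3-bromo-4-hydroxybenzaldehyde | O=Cc1ccc(O)c(Br)c1 | starting material
6 | 4-(benzyloxy)-3-bromobenzaldehyde | O=Cc1ccc(OCc2ccccc2)c(Br)c1 | intermediate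
7 | 4-(benzyloxy)-3-(4,4,5,5-tetramethyl-1,3,2-dioxaborolan-2-yl)benzaldehyde | O=Cc1ccc(OCc2ccccc2)c(B2OC(C)(C)C(C)(C)O2)c1 | intermediate
8 | 4-(benzyloxy)-3-(5,7,4'-tri-O-benzylapigenin-6-yl)benzaldehyde | O=Cc1ccc(OCc2ccccc2)c(-c2c(OCc3ccccc3)cc3oc(-c4ccc(OCc5ccccc5)cc4)cc(=O)c3c2OCc2ccccc2)c1 | intermediate
9 | (E)-1-methoxy-3-(trimethylsilyloxy)buta-1,3-diene | CO/C=C/C(=C)O[Si](C)(C)C | starting material
10 | (5S,1E)-5-Ar-1-methoxy-5-(trimethylsilyloxy)pent-1-en-3-one | CO/C=C/C(=O)C[C@@H](c1ccc(OCc2ccccc2)c(-c2c(OCc3ccccc3)cc3oc(-c4ccc(OCc5ccccc5)cc4)cc(=O)c3c2OCc2ccccc2)c1)O[Si](C)(C)C | intermediate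
11 | (2S)-2-Ar-2,3-dihydro-4H-pyran-4-one | O=C1C[C@@H](c2ccc(OCc3ccccc3)c(-c3c(OCc4ccccc4)cc4oc(-c5ccc(OCc6ccccc6)cc5)cc(=O)c4c3OCc3ccccc3)c2)OC=C1 | intermediate
12 | (2S)-2-Ar-6-chloro-5-(phenylsulfanyl)tetrahydropyran-4-one (C5, C6 undefined) | O=C1C[C@@H](c2ccc(OCc3ccccc3)c(-c3c(OCc4ccccc4)cc4oc(-c5ccc(OCc6ccccc6)cc5)cc(=O)c4c3OCc3ccccc3)c2)OC(Cl)C1Sc1ccccc1 | intermediate
13 | (2S)-2-Ar-5-(phenylsulfanyl)-2,3-dihydro-4H-pyran-4-one | O=C1C[C@@H](c2ccc(OCc3ccccc3)c(-c3c(OCc4ccccc4)cc4oc(-c5ccc(OCc6ccccc6)cc5)cc(=O)c4c3OCc3ccccc3)c2)OC=C1Sc1ccccc1 | intermediate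
14 | (2S)-2-Ar-5-(phenylsulfinyl)-2,3-dihydro-4H-pyran-4-one (sulfur epimers) | O=C1C[C@@H](c2ccc(OCc3ccccc3)c(-c3c(OCc4ccccc4)cc4oc(-c5ccc(OCc6ccccc6)cc5)cc(=O)c4c3OCc3ccccc3)c2)OC=C1S(=O)c1ccccc1 | intermediate
15 | 1,1-dimethoxyethene | C=C(OC)OC | starting material
16 | 4,4-dimethoxybut-3-en-2-one | CC(=O)C=C(OC)OC | intermediate
17 | 1,1-dimethoxy-3-(trimethylsilyloxy)buta-1,3-diene | COC(OC)=CC(=C)O[Si](C)(C)C | intermediate
18 | (2S)-2-Ar-5,5-dimethoxy-4a-(phenylsulfinyl)-7-(trimethylsilyloxy)-2,3,4a,5,8,8a-hexahydrochromen-4-one (cis ring fusion, C4a, C8a and S as mixture) | O=C1C[C@@H](c2ccc(OCc3ccccc3)c(-c3c(OCc4ccccc4)cc4oc(-c5ccc(OCc6ccccc6)cc5)cc(=O)c4c3OCc3ccccc3)c2)OC2CC(O[Si](C)(C)C)=CC(OC)(OC)C12S(=O)c1ccccc1 | intermediate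
19 | (2S)-2-Ar-5,5-dimethoxy-7-(trimethylsilyloxy)-2,3,5,8-tetrahydrochromen-4-one | O=C1C[C@@H](c2ccc(OCc3ccccc3)c(-c3c(OCc4ccccc4)cc4oc(-c5ccc(OCc6ccccc6)cc5)cc(=O)c4c3OCc3ccccc3)c2)OC2=C1C(OC)(OC)C=C(O[Si](C)(C)C)C2 | intermediate
20 | (2S)-4'-(benzyloxy)-5-methoxy-7-(trimethylsilyloxy)-3'-(5,7,4'-tri-O-benzylapigenin-6-yl)flavanone | COc1cc(O[Si](C)(C)C)cc2c1C(=O)C[C@@H](c1ccc(OCc3ccccc3)c(-c3c(OCc4ccccc4)cc4oc(-c5ccc(OCc6ccccc6)cc5)cc(=O)c4c3OCc3ccccc3)c1)O2 | intermediate
21 | (2S)-4'-(benzyloxy)-7-hydroxy-5-methoxy-3'-(5,7,4'-tri-O-benzylapigenin-6-yl)flavanone | COc1cc(O)cc2c1C(=O)C[C@@H](c1ccc(OCc3ccccc3)c(-c3c(OCc4ccccc4)cc4oc(-c5ccc(OCc6ccccc6)cc5)cc(=O)c4c3OCc3ccccc3)c1)O2 | intermediate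
22 | (2S)-4',7-dihydroxy-5-methoxy-3'-(apigenin-6-yl)flavanone, CNP0332590.1 | COc1cc(O)cc2c1C(=O)C[C@@H](c1ccc(O)c(-c3c(O)cc4oc(-c5ccc(O)cc5)cc(=O)c4c3O)c1)O2 | target

**Total step count:** 13.
**Longest linear sequence:** 9 steps (1, 2, 3, 6, 7, 8, 9, 12, 13).

**Steps most likely to fail**

**Step 12.**
- *What may go wrong:* the donor oxygen O1 may leave the double bond too electron-rich. The diene could then decay by hydrolysis, or by silyl transfer to the sulfinyl oxygen with Pummerer-type reduction, faster than it adds. A stepwise adduct may also expel O1 from C8a before ring A closes.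
- *Fallback:* it sets out from 8 and comes back at 22. Ring A is taken from a bought arene and ring C is closed by known flavanone chemistry.
  - Commercial 2,4-dihydroxy-6-methoxyacetophenone is benzylated at its non-chelated hydroxyl (BnBr, K2CO3, acetone) to give 4-(benzyloxy)-2-hydroxy-6-methoxyacetophenone F1.
  - Claisen-Schmidt condensation of F1 with 8 (KOH, EtOH-THF, rt) gives the (E)-2'-hydroxychalcone F2.
  - NaOAc in refluxing EtOH closes ring C by oxa-Michael addition to give the racemic penta-O-benzyl flavanone F3.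
  - Preparative HPLC on a polysaccharide chiral phase delivers the (2S)-penta-O-benzyl flavanone F4. The (2R)-penta-O-benzyl flavanone F5 is re-equilibrated with NaOAc and recycled.
  - Hydrogenolysis of F4 under the conditions of step 13 gives 22.

**Step 8.**
- *What may go wrong:* the electrophile may also attack C8'' of the trialkoxy flavone ring or C3'', or sulfenylate twice, because the push-pull alkene is only moderately nucleophilic.
- *Fallback:* it sets out from 8 and comes back at 13. Sulfur is delivered to a true silyl enol ether, which is far more nucleophilic than any arene present.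
  - Aldehyde 8 and 9 are combined in CH2Cl2 at -30 °C with [(S,S)-N,N'-bis(3,5-di-tert-butylsalicylidene)cyclohexane-1,2-diaminato]chromium tetrafluoroborate and 4 Å MS.
  - This catalyst works through a concerted cycloaddition and leaves the primary cycloadduct (2S)-2-Ar-6-methoxy-4-(trimethylsilyloxy)-3,6-dihydro-2H-pyran F6 intact.
  - PhSCl, dosed on the total silyl enol ether, is added at -78 °C and gives (2S)-2-Ar-6-methoxy-5-(phenylsulfanyl)tetrahydropyran-4-one F7.
  - Catalytic CF3CO2H then eliminates methanol to give 13, which is recrystallised if the enantiomeric purity needs raising.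

**Step 7.**
- *What may go wrong:* the Lewis-basic flavone carbonyl may sequester the titanium catalyst. The large ortho-aryl substituent may erode facial selectivity.
- *Fallback:* it sets out from 8 and comes back at 11. The metal Lewis acid is replaced by hydrogen-bond catalysis and a more reactive amino diene.
  - Aldehyde 8 and commercial (E)-1-(dimethylamino)-3-(tert-butyldimethylsilyloxy)buta-1,3-diene are combined in toluene at -40 °C with 20 mol % of the tetra(1-naphthyl)-TADDOL antipode that exposes the Si face.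
  - This gives (2S)-2-Ar-6-(dimethylamino)-4-(tert-butyldimethylsilyloxy)-3,6-dihydro-2H-pyran F8.
  - Acetyl chloride at -78 °C converts F8 into 11.

**Further compounds**
F1 | step 12 | 4-(benzyloxy)-2-hydroxy-6-methoxyacetophenone | CC(=O)c1c(O)cc(OCc2ccccc2)cc1OC
F2 | step 12 | (E)-1-[4-(benzyloxy)-2-hydroxy-6-methoxyphenyl]-3-Ar-prop-2-en-1-one | COc1cc(OCc2ccccc2)cc(O)c1C(=O)/C=C/c1ccc(OCc2ccccc2)c(-c2c(OCc3ccccc3)cc3oc(-c4ccc(OCc5ccccc5)cc4)cc(=O)c3c2OCc2ccccc2)c1
F3 | step 12 | racemic 7,4'-bis(benzyloxy)-5-methoxy-3'-(5,7,4'-tri-O-benzylapigenin-6-yl)flavanone | COc1cc(OCc2ccccc2)cc2c1C(=O)CC(c1ccc(OCc3ccccc3)c(-c3c(OCc4ccccc4)cc4oc(-c5ccc(OCc6ccccc6)cc5)cc(=O)c4c3OCc3ccccc3)c1)O2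
F4 | step 12 | (2S)-7,4'-bis(benzyloxy)-5-methoxy-3'-(5,7,4'-tri-O-benzylapigenin-6-yl)flavanone | COc1cc(OCc2ccccc2)cc2c1C(=O)C[C@@H](c1ccc(OCc3ccccc3)c(-c3c(OCc4ccccc4)cc4oc(-c5ccc(OCc6ccccc6)cc5)cc(=O)c4c3OCc3ccccc3)c1)O2
F5 | step 12 | (2R)-7,4'-bis(benzyloxy)-5-methoxy-3'-(5,7,4'-tri-O-benzylapigenin-6-yl)flavanone | COc1cc(OCc2ccccc2)cc2c1C(=O)C[C@H](c1ccc(OCc3ccccc3)c(-c3c(OCc4ccccc4)cc4oc(-c5ccc(OCc6ccccc6)cc5)cc(=O)c4c3OCc3ccccc3)c1)O2
F6 | step 8 | (2S)-2-Ar-6-methoxy-4-(trimethylsilyloxy)-3,6-dihydro-2H-pyran | COC1C=C(O[Si](C)(C)C)C[C@@H](c2ccc(OCc3ccccc3)c(-c3c(OCc4ccccc4)cc4oc(-c5ccc(OCc6ccccc6)cc5)cc(=O)c4c3OCc3ccccc3)c2)O1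
F7 | step 8 | (2S)-2-Ar-6-methoxy-5-(phenylsulfanyl)tetrahydropyran-4-one | O=C1C[C@@H](c2ccc(OCc3ccccc3)c(-c3c(OCc4ccccc4)cc4oc(-c5ccc(OCc6ccccc6)cc5)cc(=O)c4c3OCc3ccccc3)c2)OC(OC)C1Sc1ccccc1
F8 | step 7 | (2S)-2-Ar-6-(dimethylamino)-4-(tert-butyldimethylsilyloxy)-3,6-dihydro-2H-pyran | CN(C)C1C=C(O[Si](C)(C)C(C)(C)C)C[C@@H](c2ccc(OCc3ccccc3)c(-c3c(OCc4ccccc4)cc4oc(-c5ccc(OCc6ccccc6)cc5)cc(=O)c4c3OCc3ccccc3)c2)O1
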